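## Retrosynthetic overview

1. The strategy rests on the Z-trisubstituted alkene C5(C16)=C6. It is the only C=C of the ten-membered ring B (C1–C10) and lies between C4–OAc and the lactone carbon C7. Cutting it gives seco-diene 43, with an isopropenyl group on C4 and a vinyl group on C7.
2. West arm (C3–C5, C16): Mukaiyama aldol of the C2 aldehyde 37 with the silyl dienol ether of 3-methylbut-3-en-2-one, then a hydroxyl-directed anti reduction at C4.
3. East arm: γ-lactone ring C (C7, C8, C17, C19, O) is closed by a SmI2 Reformatsky reaction of a C7 2-bromopropanoate onto the C8 ketone. C7 comes from an asymmetric alkoxyallylboration and C9 from a chelate-controlled vinyl addition.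
4. Ring A: auxiliary-controlled Diels–Alder reaction (C1, C10, C11), iodolactonisation (C12), and tethered hydrosilylation–oxidation (C14).
5. Order of ring formation: ring A (step 3), lactone ring C (step 20), ten-membered ring B (step 28).

Key step: step 28

Remark: briarane numbering (C1–C20) is used for all compounds. β is the face of ring A that carries C15, and α is the opposite face. Racemic 32 is used because its stereocentre is lost in the enolate.

## Route

Step 1
Reactants: 1 glyoxylic acid (as monohydrate); 2 methyl 2-(triphenyl-λ5-phosphanylidene)propanoate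
Product: 3 (E)-4-methoxy-3-methyl-4-oxobut-2-enoic acid (mesaconate half ester; free acid = future C9, ester = future C2)
Conditions: CH2Cl2, 0 °C to rt
Reagents that add atoms: none
Why: Wittig olefination with a stabilised α-branched ylide should give the E alkene (the two carbonyl groups trans) and differentiates the two carboxyl termini from the start.

Step 2
Reactants: 3 mesaconate half ester; 4 (S)-4-benzyl-1,3-oxazolidin-2-one
Product: 6 N-enoyl imide (E alkene kept), via mixed pivalic anhydride 5 (not isolated)
Conditions: t-BuCOCl, Et3N, THF, −20 °C; then 4, LiCl, −20 °C to rt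
Reagents that add atoms: pivaloyl chloride CC(C)(C)C(=O)Cl (its atoms stay in 5 only)
Why: N-acylation of an oxazolidinone through a mixed pivalic anhydride is standard for enoic acids, because the nitrogen attacks the less hindered enoyl carbonyl and the alkene geometry is untouched.

Step 3
Reactants: 6 N-enoyl imide; 7 (E)-penta-1,3-diene
Product: 8 Diels–Alder adduct: cyclohexene (C12=C13) with C1 (β-CH3 = C15, α-CO2Me = C2), C10 (β-acyl C9) and C11 (β-CH3 = C20)
Conditions: Et2AlCl (1.4 equiv), CH2Cl2, −78 to −20 °C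
Reagents that add atoms: none
Why: Auxiliary-controlled Lewis acid-promoted Diels–Alder reaction, in which the aluminium-chelated s-cis imide is the dominant acceptor, so the CH2 terminus of the diene bonds to C1 and the methyl-bearing terminus to C10; the imide carbonyl sits endo (C9 cis to C20), the E alkene fixes C2 trans to C9, and the benzyl group blocks the Cα-Re face, so C1, C10 and C11 form in the absolute sense of the target.

Step 4
Reactants: 8 Diels–Alder adduct
Product: 10 C9 carboxylic acid, via peroxy acid 9 (not isolated)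
Conditions: LiOH, 30% H2O2, THF/H2O, 0 °C; then Na2SO3; then HCl
Reagents that add atoms: hydrogen peroxide OO
Why: Hydroperoxide cleavage of an N-acyloxazolidinone attacks the exocyclic carbonyl even in hindered imides, sulfite reduces the percarboxylate, and the methyl ester on quaternary C1 is too hindered to be saponified.

Step 5
Reactants: 10 C9 carboxylic acid
Product: 11 iodolactone (γ-lactone C9(=O)–O–C12 on the β face, α-iodide at C13)
Conditions: I2, NaHCO3, MeCN/H2O, 0 °C to rt, dark
Reagents that add atoms: iodine II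
Why: Iodolactonisation, in which the iodonium ion forms reversibly on the free α face and the β-oriented C9 carboxylate attacks C12 anti, giving the 6-oxabicyclo[3.2.1]octanone and fixing the C12 oxygen β, cis to C9 and C20.

Step 6
Reactants: 11 iodolactone
Product: 12 unsaturated lactone (C13=C14)
Conditions: DBU, toluene, 80 °C
Reagents that add atoms: none
Why: E2 dehydroiodination, in which the axial C13–I bond of the locked bicycle is antiperiplanar only to the axial β hydrogen on C14, so the alkene can form only as C13=C14.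

Step 7
Reactants: 12 unsaturated lactone
Product: 13 triol (α-C2H2OH, β-C9H2OH, β-C12–OH, C13=C14)
Conditions: LiAlH4, THF, 0 °C to reflux
Reagents that add atoms: none
Why: Exhaustive hydride reduction of the lactone and the ester touches no stereocentre and avoids any basic equilibration at C10.

Step 8
Reactants: 13 triol
Product: 16 tetraol (new α-C14–OH; C13 is CH2), via tris-dimethylsilyl ether 14 (not isolated), via oxasilolane 15 (not isolated)
Conditions: (HMe2Si)2NH, rt; H2PtCl6·6H2O (cat.), THF, 60 °C; then 30% H2O2, KF, KHCO3, THF/MeOH, rt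
Reagents that add atoms: 1,1,3,3-tetramethyldisilazane C[SiH](C)N[SiH](C)C (its atoms stay in 14 and 15 only); hydrogen peroxide OO
Why: Intramolecular hydrosilylation followed by Tamao oxidation, in which only the homoallylic C2–O–SiHMe2 tether reaches the alkene through a five-membered (5-exo) ring, so Si goes to C14 and H to C13, syn on the α face, and the C–Si bond is oxidised with retention.

Step 9
Reactants: 16 tetraol
Product: 17 C2/C14 acetonide with free C9H2OH and C12–OH
Conditions: Me2C(OMe)2, PPTS, acetone, rt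
Reagents that add atoms: 2,2-dimethoxypropane COC(C)(C)OC
Why: Thermodynamic acetalisation selects the C2/C14 pair, the only diol of 16 that can close a six-membered dioxane (O12 and O14 are trans, and all other pairs need seven-membered rings).

Step 10
Reactants: 17 acetonide diol
Product: 19 saturated γ-lactone C9(=O)–O–C12, via lactol 18 (not isolated)
Conditions: TEMPO (cat.), PhI(OAc)2 (2.5 equiv), CH2Cl2, rt
Reagents that add atoms: none
Why: Oxoammonium oxidation is selective for the primary C9 alcohol, and the cis C12 hydroxyl traps the aldehyde as lactol 18, which is oxidised faster than it can be intercepted, so the oxidation is run through to the lactone.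

Step 11
Reactants: 19 saturated γ-lactone
Product: 18 bicyclic lactol (C9H(OH)–O–C12)
Conditions: i-Bu2AlH (1.1 equiv), CH2Cl2, −78 °C; Rochelle salt
Reagents that add atoms: none
Why: Half-reduction of a lactone with i-Bu2AlH at low temperature stops at the aluminium hemiacetal and returns the lactol with C9 and O12 still held together.

Step 12
Reactants: 18 lactol; 20 vinylmagnesium bromide
Product: 21 diol with C9(OH)–CH=CH2 (C9 configured as in the target) and β-C12–OH
Conditions: CH2=CHMgBr (3 equiv), THF, −78 to 0 °C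
Reagents that add atoms: none
Why: Grignard addition to a lactol, in which deprotonation opens 18 to the C12 magnesium alkoxide and the C9 aldehyde; their 1,3-diaxial chelate turns the carbonyl oxygen over ring A towards O12, so vinyl attacks the exposed face anti to the C10–C1 bond (the chelate and Felkin–Anh models agree) and sets C9.

Step 13
Reactants: 21 diol
Product: 22 C12 tert-butyldimethylsilyl ether with free C9–OH
Conditions: TBSCl (1.1 equiv), imidazole, DMF, 0 °C
Reagents that add atoms: tert-butyldimethylsilyl chloride CC(C)(C)[Si](C)(C)Cl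
Why: Sterically differentiated silylation, because C12–OH has a CH2 neighbour whereas C9–OH is buried next to C10 and quaternary C1, so the ring hydroxyl should react first.

Step 14
Reactants: 22 C12 silyl ether
Product: 23 C9 allylic acetate
Conditions: Ac2O, pyridine, DMAP, CH2Cl2, rt
Reagents that add atoms: acetic anhydride CC(=O)OC(C)=O
Why: DMAP-catalysed acetylation installs the C9 acetate of the target before ring C exists, which excludes a later translactonisation onto O9.

Step 15
Reactants: 23 C9 allylic acetate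
Product: 25 α-acetoxy aldehyde (C8 = CHO), via secondary ozonide 24 (not isolated)
Conditions: O3, CH2Cl2, −78 °C; then PPh3
Reagents that add atoms: ozone [O-][O+]=O
Why: Ozonolysis with reductive work-up cleaves the only alkene of 23, and the neutral conditions spare the epimerisable C9 centre.

Step 16
Reactants: 25 α-acetoxy aldehyde; 26 allyl 4-methoxyphenyl ether
Product: 29 syn adduct C8(OH)–C7(OC6H4OMe)–CH=CH2, via Z-alkoxyallylborane 27 (not isolated), via borinate 28 (not isolated)
Conditions: 26, s-BuLi, THF, −78 °C; (+)-Ipc2BOMe (from (−)-α-pinene); BF3·OEt2; 25, −78 °C; then pH 7 buffer, MeOH, 30% H2O2, 0 °C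
Reagents that add atoms: (+)-B-methoxydiisopinocampheylborane COB([C@H]1C[C@H]2C[C@@H]([C@@H]1C)C2(C)C)[C@H]1C[C@H]2C[C@@H]([C@@H]1C)C2(C)C (its atoms stay in 27 and 28 only)
Why: Asymmetric γ-alkoxyallylboration through a chair transition state, in which this borane antipode attacks the Re face of the C8 aldehyde under reagent control and the Z-alkoxyallyl unit gives the syn C7/C8 pair; this sets C7 as in the target, C8 is erased in step 17, and the buffered peroxide work-up spares the acetate.

Step 17
Reactants: 29 syn adduct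
Product: 30 C8 ketone flanked by C9–OAc and C7–OC6H4OMe
Conditions: Dess–Martin periodinane, NaHCO3, CH2Cl2, 0 °C to rt
Reagents that add atoms: none
Why: Dess–Martin oxidation works under buffered non-basic conditions, so the acidic allylic C7–H is not enolised and the vinyl group stays out of conjugation.

Step 18
Reactants: 30 C8 ketone
Product: 31 α-hydroxy ketone (free C7–OH)
Conditions: (NH4)2Ce(NO3)6, MeCN/H2O, 0 °C, short contact
Reagents that add atoms: none
Why: Oxidative dearylation of a p-methoxyphenyl ether by tetravalent cerium releases the alcohol and benzoquinone without base, and the silyl ether, acetate, vinyl group and (at 0 °C) the acetonide are expected to survive.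

Step 19
Reactants: 31 α-hydroxy ketone; 32 2-bromopropanoyl bromide (racemic)
Product: 33 C7 2-bromopropanoate (epimers at the C–Br carbon)
Conditions: pyridine, CH2Cl2, −30 °C
Reagents that add atoms: none
Why: O-acylation of the only free hydroxyl with an acid bromide and a weak base places the latent C17–C19 enolate on O7, and the C–Br configuration is irrelevant.

Step 20
Reactants: 33 C7 2-bromopropanoate
Product: 34 β-hydroxy-γ-lactone (ring C closed; C8–OH, C7 vinyl and C18 cis, C9 on the opposite face)
Conditions: SmI2 (2.5 equiv), THF, −78 °C; then aq NH4Cl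
Reagents that add atoms: none
Why: Intramolecular samarium Reformatsky reaction, in which fast reduction of the C–Br bond gives the ester enolate regiospecifically and without base; C17 adds to the C8 ketone so that the bulky C9 substituent ends trans to the C7 vinyl group and to the C17 methyl group, so C7 controls C8 and C17 (the latter is also the thermodynamic epimer).

Step 21
Reactants: 34 β-hydroxy-γ-lactone
Product: 35 triol (C2H2OH, α-C14–OH, C8–OH)
Conditions: PPTS, MeOH, rt
Reagents that add atoms: none
Why: Mild transacetalisation removes the strained six-membered acetonide, while the hindered secondary TBS ether, the acetate and the lactone are stable to PPTS.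

Step 22
Reactants: 35 triol
Product: 36 tris(trimethylsilyl) ether (O2, O14, O8)
Conditions: N-(trimethylsilyl)imidazole, CH2Cl2, rt
Reagents that add atoms: N-(trimethylsilyl)imidazole C[Si](C)(C)n1ccnc1
Why: Exhaustive silylation with a powerful neutral silyl donor also caps the tertiary C8–OH, which would otherwise close a six-membered lactol on the C2 aldehyde made in the next step.

Step 23
Reactants: 36 tris(trimethylsilyl) ether
Product: 37 C2 aldehyde with C14–OTMS and C8–OTMS
Conditions: (COCl)2, DMSO, CH2Cl2, −78 to −30 °C; then Et3N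
Reagents that add atoms: none
Why: Swern oxidation of silyl ethers, in which the chlorosulfonium salt desilylates and oxidises only the primary trimethylsilyl ether and leaves the secondary and tertiary ones in place.

Step 24
Reactants: 38 3-methylbut-3-en-2-one
Product: 39 2-(trimethylsilyloxy)-3-methylbuta-1,3-diene
Conditions: TMSOTf, Et3N, Et2O, 0 °C
Reagents that add atoms: trimethylsilyl triflate C[Si](C)(C)OS(=O)(=O)C(F)(F)F
Why: Soft enolisation and silylation of a methyl ketone whose acetyl CH3 group is its only α-enolisable site gives the cross-conjugated silyl dienol ether.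

Step 25
Reactants: 37 C2 aldehyde; 39 silyl dienol ether
Product: 40 β-hydroxy enone C2(OH)–C3H2–C4(=O)–C5(CH3)=CH2 (O14 and O8 still silylated)
Conditions: BF3·OEt2, CH2Cl2, −78 °C; aq NaHCO3
Reagents that add atoms: none
Why: Mukaiyama aldol through an open, non-chelated transition state, in which the carbonyl oxygen lies syn to axial C15 and antiparallel to the C14–O dipole (polar 1,3-model) while the C9 arm blocks one flank, so the nucleophile should attack the Re face anti to the C1–C10 bond and set C2 as in the target.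

Step 26
Reactants: 40 β-hydroxy enone
Product: 42 tetraol with anti C2/C4 diol plus free C14–OH and C8–OH, via bis-trimethylsilyl diol 41 (not isolated)
Conditions: Me4NBH(OAc)3, MeCN/AcOH, −30 °C; then citric acid, MeOH, rt
Reagents that add atoms: none
Why: Evans–Saksena reduction, in which the C2 hydroxyl binds boron and delivers hydride intramolecularly through a chair to give the 1,3-anti diol (C4 set from C2; 1,2-reduction of the enone only), and the mild acidic methanolysis then strips the two trimethylsilyl ethers but not the TBS ether.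

Step 27
Reactants: 42 tetraol
Product: 43 seco-diene: acetates at C2, C4, C9 and C14, free tertiary C8–OH, C12–OTBS, C4 isopropenyl, C7 vinyl
Conditions: Ac2O, pyridine, DMAP, CH2Cl2, rt
Reagents that add atoms: acetic anhydride CC(=O)OC(C)=O
Why: DMAP-catalysed acetylation takes the three secondary hydroxyls, while the fully substituted, crowded C8 hydroxyl is expected to stay free under these conditions.

Step 28
Reactants: 43 seco-diene
Product: 44 C12 silyl ether of the target (ring B closed, 5Z)
Conditions: second-generation Grubbs catalyst RuCl2(=CHPh)(PCy3)(H2IMes) (20 mol %, in portions), 1,4-benzoquinone (cat.), toluene, 1 mM, 80–110 °C, argon stream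
Reagents that add atoms: none
Why: The catalyst first exchanges its benzylidene with the monosubstituted C7 vinyl group (the isopropenyl group is too hindered to initiate), the resulting C6 ruthenium alkylidene adds across C5(C16)=CH2 in a [2+2] sense, and cycloreversion of the ruthenacyclobutane forms C5=C6 and expels a methylidene that leaves as ethene. This is ring-closing olefin metathesis to a medium-ring trisubstituted cycloalkene, a known reaction type. The ten-membered ring B (C1–C10) closes by this intramolecular [2+2]/retro-[2+2] sequence between the ends of the C2–C5 arm and the C9–C6 arm, which are gauche on the trans-substituted C1–C10 bond of ring A and are turned inward by the rigid γ-lactone. No stereocentre is created; only the alkene geometry is at stake, and Z (C4 and C7 cis) is expected because an E trisubstituted alkene between C4–OAc and the lactone would be far more strained in this frame, and the reversibility of metathesis at this temperature allows correction. The step needs ring closure to outrun intermolecular coupling, which is secured by high dilution, portionwise catalyst addition and removal of ethene; 43 holds no other C=C bond, and benzoquinone suppresses isomerisation of the allylic C4 and C7 positions by ruthenium hydrides.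

Step 29
Reactants: 44 C12 silyl ether of the target
Product: 45 target CNP0183630.2
Conditions: HF·pyridine, pyridine, THF, 0 °C to rt
Reagents that add atoms: none
Why: Buffered fluoride cleavage of the secondary TBS ether is compatible with the four acetates, the β-hydroxy lactone and the allylic positions, and no neighbouring acetate is placed to migrate onto O12 (O14 is 1,3-trans).

## Compound list

1 | glyoxylic acid | O=CC(=O)O | starting material
2 | methyl 2-(triphenyl-λ5-phosphanylidene)propanoate | COC(=O)C(C)=P(c1ccccc1)(c1ccccc1)c1ccccc1 | starting material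
3 | (E)-4-methoxy-3-methyl-4-oxobut-2-enoic acid | COC(=O)/C(C)=C/C(=O)O | intermediate
4 | (S)-4-benzyl-1,3-oxazolidin-2-one | O=C1N[C@@H](Cc2ccccc2)CO1 | starting material
5 | mixed pivalic anhydride of 3 | COC(=O)/C(C)=C/C(=O)OC(=O)C(C)(C)C | intermediate
6 | methyl (E)-4-[(S)-4-benzyl-2-oxooxazolidin-3-yl]-2-methyl-4-oxobut-2-enoate | COC(=O)/C(C)=C/C(=O)N1C(=O)OC[C@@H]1Cc1ccccc1 | intermediate
7 | (E)-penta-1,3-diene | C/C=C/C=C | starting material
8 | Diels–Alder adduct (ring A, C12=C13; C15, C9, C20 β; C2 ester α) | C[C@H]1C=CC[C@](C)(C(=O)OC)[C@H]1C(=O)N2C(=O)OC[C@@H]2Cc3ccccc3 | intermediate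
9 | C9 peroxy acid | C[C@H]1C=CC[C@](C)(C(=O)OC)[C@H]1C(=O)OO | intermediate
10 | C9 carboxylic acid | C[C@H]1C=CC[C@](C)(C(=O)OC)[C@H]1C(=O)O | intermediate
11 | iodolactone (O12 β, I13 α) | I[C@@H]1C[C@](C)(C(=O)OC)[C@@H]2[C@@H](C)[C@H]1OC2=O | intermediate
12 | unsaturated lactone (C13=C14) | C1=C[C@](C)(C(=O)OC)[C@@H]2[C@@H](C)[C@H]1OC2=O | intermediate
13 | triol (C2H2OH, C9H2OH, C12–OH, C13=C14) | O[C@H]1C=C[C@](C)(CO)[C@@H](CO)[C@H]1C | intermediate
14 | tris(dimethylsilyl) ether of 13 | C[SiH](C)O[C@H]1C=C[C@](C)(CO[SiH](C)C)[C@@H](CO[SiH](C)C)[C@H]1C | intermediate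
15 | 1-oxa-2-silacyclopentane (Si on α-C14, O on C2) | C[Si]2(C)[C@H]1C[C@H](O[SiH](C)C)[C@H](C)[C@H](CO[SiH](C)C)[C@@]1(C)CO2 | intermediate
16 | tetraol (α-C14–OH, β-C12–OH, C2H2OH, C9H2OH) | O[C@H]1C[C@H](O)[C@H](C)[C@H](CO)[C@@]1(C)CO | intermediate
17 | C2/C14 acetonide diol | CC1(C)OC[C@@]2(C)[C@H](C[C@H](O)[C@H](C)[C@@H]2CO)O1 | intermediate
18 | bicyclic lactol C9H(OH)–O–C12 | CC1(C)OC[C@@]2(C)[C@H](C[C@H]3[C@H](C)[C@@H]2C(O)O3)O1 | intermediate
19 | saturated γ-lactone C9(=O)–O–C12 | CC1(C)OC[C@@]2(C)[C@H](C[C@H]3[C@H](C)[C@@H]2C(=O)O3)O1 | intermediate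
20 | vinylmagnesium bromide | C=C[Mg]Br | starting material
21 | C9 allylic alcohol / C12 alcohol diol | CC1(C)OC[C@@]2(C)[C@H](C[C@H](O)[C@H](C)[C@@H]2[C@@H](O)C=C)O1 | intermediate
22 | C12 TBS ether | CC1(C)OC[C@@]2(C)[C@H](C[C@H](O[Si](C)(C)C(C)(C)C)[C@H](C)[C@@H]2[C@@H](O)C=C)O1 | intermediate
23 | C9 allylic acetate | CC1(C)OC[C@@]2(C)[C@H](C[C@H](O[Si](C)(C)C(C)(C)C)[C@H](C)[C@@H]2[C@@H](OC(C)=O)C=C)O1 | intermediate
24 | secondary ozonide of 23 | CC1(C)OC[C@@]2(C)[C@H](C[C@H](O[Si](C)(C)C(C)(C)C)[C@H](C)[C@@H]2[C@@H](OC(C)=O)C3OCOO3)O1 | intermediate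
25 | α-acetoxy aldehyde (C8 = CHO) | CC1(C)OC[C@@]2(C)[C@H](C[C@H](O[Si](C)(C)C(C)(C)C)[C@H](C)[C@@H]2[C@@H](OC(C)=O)C=O)O1 | intermediate
26 | allyl 4-methoxyphenyl ether | C=CCOc1ccc(OC)cc1 | starting material
27 | (Z)-[3-(4-methoxyphenoxy)allyl]diisopinocampheylborane | COc1ccc(O/C=C\CB([C@H]2C[C@H]3C[C@@H]([C@@H]2C)C3(C)C)[C@H]2C[C@H]3C[C@@H]([C@@H]2C)C3(C)C)cc1 | intermediate
28 | C8 diisopinocampheylborinate of 29 | CC1(C)OC[C@@]2(C)[C@H](C[C@H](O[Si](C)(C)C(C)(C)C)[C@H](C)[C@@H]2[C@@H](OC(C)=O)[C@H](OB([C@H]3C[C@H]4C[C@@H]([C@@H]3C)C4(C)C)[C@H]3C[C@H]4C[C@@H]([C@@H]3C)C4(C)C)[C@@H](Oc3ccc(OC)cc3)C=C)O1 | intermediate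
29 | syn adduct (C8–OH, C7–OC6H4OMe, vinyl) | CC1(C)OC[C@@]2(C)[C@H](C[C@H](O[Si](C)(C)C(C)(C)C)[C@H](C)[C@@H]2[C@@H](OC(C)=O)[C@H](O)[C@@H](Oc3ccc(OC)cc3)C=C)O1 | intermediate
30 | C8 ketone | CC1(C)OC[C@@]2(C)[C@H](C[C@H](O[Si](C)(C)C(C)(C)C)[C@H](C)[C@@H]2[C@@H](OC(C)=O)C(=O)[C@@H](Oc3ccc(OC)cc3)C=C)O1 | intermediate
31 | α-hydroxy ketone (C7–OH) | CC1(C)OC[C@@]2(C)[C@H](C[C@H](O[Si](C)(C)C(C)(C)C)[C@H](C)[C@@H]2[C@@H](OC(C)=O)C(=O)[C@@H](O)C=C)O1 | intermediate
32 | 2-bromopropanoyl bromide | CC(Br)C(=O)Br | starting material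
33 | C7 2-bromopropanoate | CC1(C)OC[C@@]2(C)[C@H](C[C@H](O[Si](C)(C)C(C)(C)C)[C@H](C)[C@@H]2[C@@H](OC(C)=O)C(=O)[C@@H](OC(=O)C(C)Br)C=C)O1 | intermediate
34 | β-hydroxy-γ-lactone (ring C) | CC1(C)OC[C@@]2(C)[C@H](C[C@H](O[Si](C)(C)C(C)(C)C)[C@H](C)[C@@H]2[C@@H](OC(C)=O)[C@@]3(O)[C@H](C=C)OC(=O)[C@@H]3C)O1 | intermediate
35 | triol (C2H2OH, C14–OH, C8–OH) | O[C@H]1C[C@H](O[Si](C)(C)C(C)(C)C)[C@H](C)[C@H]([C@@H](OC(C)=O)[C@@]2(O)[C@H](C=C)OC(=O)[C@@H]2C)[C@@]1(C)CO | intermediate
36 | tris(trimethylsilyl) ether | C[Si](C)(C)O[C@H]1C[C@H](O[Si](C)(C)C(C)(C)C)[C@H](C)[C@H]([C@@H](OC(C)=O)[C@@]2(O[Si](C)(C)C)[C@H](C=C)OC(=O)[C@@H]2C)[C@@]1(C)CO[Si](C)(C)C | intermediate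
37 | C2 aldehyde (O14, O8 silylated) | C[Si](C)(C)O[C@H]1C[C@H](O[Si](C)(C)C(C)(C)C)[C@H](C)[C@H]([C@@H](OC(C)=O)[C@@]2(O[Si](C)(C)C)[C@H](C=C)OC(=O)[C@@H]2C)[C@@]1(C)C=O | intermediate
38 | 3-methylbut-3-en-2-one | CC(=O)C(C)=C | starting material
39 | 2-(trimethylsilyloxy)-3-methylbuta-1,3-diene | C=C(C)C(=C)O[Si](C)(C)C | intermediate
40 | β-hydroxy enone (aldol) | C[Si](C)(C)O[C@H]1C[C@H](O[Si](C)(C)C(C)(C)C)[C@H](C)[C@H]([C@@H](OC(C)=O)[C@@]2(O[Si](C)(C)C)[C@H](C=C)OC(=O)[C@@H]2C)[C@@]1(C)[C@H](O)CC(=O)C(C)=C | intermediate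
41 | anti C2/C4 diol, O14 and O8 silylated | C[Si](C)(C)O[C@H]1C[C@H](O[Si](C)(C)C(C)(C)C)[C@H](C)[C@H]([C@@H](OC(C)=O)[C@@]2(O[Si](C)(C)C)[C@H](C=C)OC(=O)[C@@H]2C)[C@@]1(C)[C@H](O)C[C@@H](O)C(C)=C | intermediate
42 | tetraol (C2, C4, C14, C8 hydroxyls free) | O[C@H]1C[C@H](O[Si](C)(C)C(C)(C)C)[C@H](C)[C@H]([C@@H](OC(C)=O)[C@@]2(O)[C@H](C=C)OC(=O)[C@@H]2C)[C@@]1(C)[C@H](O)C[C@@H](O)C(C)=C | intermediate
43 | seco-diene (metathesis precursor) | CC(=O)O[C@H]1C[C@H](O[Si](C)(C)C(C)(C)C)[C@H](C)[C@H]([C@@H](OC(C)=O)[C@@]2(O)[C@H](C=C)OC(=O)[C@@H]2C)[C@@]1(C)[C@H](OC(C)=O)C[C@@H](OC(C)=O)C(C)=C | intermediate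
44 | C12 silyl ether of the target | CC(=O)O[C@H]1C[C@H](O[Si](C)(C)C(C)(C)C)[C@H](C)[C@@H]2[C@@H](OC(C)=O)[C@@]3(O)[C@H](/C=C(/C)[C@H](OC(C)=O)C[C@@H](OC(C)=O)[C@]21C)OC(=O)[C@@H]3C | intermediate
45 | CNP0183630.2 | CC(=O)O[C@H]1C[C@H](O)[C@H](C)[C@@H]2[C@@H](OC(C)=O)[C@@]3(O)[C@H](/C=C(/C)[C@H](OC(C)=O)C[C@@H](OC(C)=O)[C@]21C)OC(=O)[C@@H]3C | target

## Step count and risks

Total step count: 29. Longest linear sequence: 28 (steps 1–23 and 25–29; step 24 is a one-step side branch).

Steps most likely to fail:

1. **Step 28.** The C6 alkylidene may fail to engage the isopropenyl group shielded by the C4 acetate. Intermolecular coupling through the vinyl groups, catalyst decay and double-bond migration could then outrun ring closure. The fallback closes the ring one step earlier on a reshaped precursor.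
   - It sets out from 42, whose allylic C4 hydroxyl is free. Allylic hydroxyl groups accelerate ruthenium metathesis, and the arm is less bulky.
   - The same catalyst in dilute toluene should give the macrocyclic tetraol F1.
   - Acetylation of its three secondary hydroxyls (Ac2O, pyridine, DMAP) comes back to the route at 44.

2. **Step 25.** Facial selectivity at the neopentyl C2 aldehyde may be poor or reversed. The fallback sets C4 by reagent control and C2 by hydride instead of carbon delivery. It sets out from 40, as whatever C2 mixture forms.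
   - Corey–Bakshi–Shibata reduction of the enone ((S)-2-methyl-CBS-oxazaborolidine, catecholborane, toluene, −78 °C; isopropenyl acts as the large group) should give the (4R)-allylic alcohol F2.
   - Acetylation of the less hindered allylic hydroxyl (Ac2O, pyridine, 0 °C) gives the C4 acetate F3.
   - Dess–Martin oxidation gives the C2 ketone F4.
   - Citric acid in MeOH removes both trimethylsilyl groups to give the β-hydroxy ketone F5.
   - Narasaka–Prasad reduction (Et2BOMe, NaBH4, THF/MeOH, −78 °C) through the O14–B–O2 chelate delivers hydride anti to the C1–C10 bond. This gives the C2/C14 syn diol F6, which has the C2 configuration of the target.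
   - Acetylation of both hydroxyls comes back to the route at 43.

3. **Step 20.** Electron transfer to the C8 ketone with loss of the α-acyloxy groups (C7–O or C9–OAc cleavage), or protonation of the enolate before ring closure, may compete with cyclisation. The fallback generates the same enolate by conjugate hydride addition. It sets out from 31.
   - Acryloyl chloride and pyridine give the C7 acrylate F7.
   - A copper hydride reductive aldol cyclisation (Cu(OAc)2·H2O cat., 1,1'-bis(diphenylphosphino)ferrocene, (Me2HSi)2O, THF, rt) reduces the acrylate to the propanoate enolate, which closes onto the C8 ketone.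
   - This comes back to the route at 34.

## Further compounds

F1 | step 28 | macrocyclic tetraol (ring B closed, 5Z; C2, C4, C14, C8 hydroxyls free; C12–OTBS) | O[C@H]1C[C@H](O[Si](C)(C)C(C)(C)C)[C@H](C)[C@@H]2[C@@H](OC(C)=O)[C@@]3(O)[C@H](/C=C(/C)[C@H](O)C[C@@H](O)[C@]21C)OC(=O)[C@@H]3C
F2 | step 25 | (4R)-allylic alcohol, C2 carbinol of either configuration, O14 and O8 silylated | C[Si](C)(C)O[C@H]1C[C@H](O[Si](C)(C)C(C)(C)C)[C@H](C)[C@H]([C@@H](OC(C)=O)[C@@]2(O[Si](C)(C)C)[C@H](C=C)OC(=O)[C@@H]2C)[C@@]1(C)C(O)C[C@@H](O)C(C)=C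
F3 | step 25 | C4 acetate with free C2 carbinol | C[Si](C)(C)O[C@H]1C[C@H](O[Si](C)(C)C(C)(C)C)[C@H](C)[C@H]([C@@H](OC(C)=O)[C@@]2(O[Si](C)(C)C)[C@H](C=C)OC(=O)[C@@H]2C)[C@@]1(C)C(O)C[C@@H](OC(C)=O)C(C)=C
F4 | step 25 | C2 ketone, C4 acetate | C[Si](C)(C)O[C@H]1C[C@H](O[Si](C)(C)C(C)(C)C)[C@H](C)[C@H]([C@@H](OC(C)=O)[C@@]2(O[Si](C)(C)C)[C@H](C=C)OC(=O)[C@@H]2C)[C@@]1(C)C(=O)C[C@@H](OC(C)=O)C(C)=C
F5 | step 25 | β-hydroxy ketone (free C14–OH and C8–OH, C2 ketone, C4 acetate) | O[C@H]1C[C@H](O[Si](C)(C)C(C)(C)C)[C@H](C)[C@H]([C@@H](OC(C)=O)[C@@]2(O)[C@H](C=C)OC(=O)[C@@H]2C)[C@@]1(C)C(=O)C[C@@H](OC(C)=O)C(C)=C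
F6 | step 25 | C2/C14 syn diol, C4 acetate | O[C@H]1C[C@H](O[Si](C)(C)C(C)(C)C)[C@H](C)[C@H]([C@@H](OC(C)=O)[C@@]2(O)[C@H](C=C)OC(=O)[C@@H]2C)[C@@]1(C)[C@H](O)C[C@@H](OC(C)=O)C(C)=C
F7 | step 20 | C7 acrylate of 31 | CC1(C)OC[C@@]2(C)[C@H](C[C@H](O[Si](C)(C)C(C)(C)C)[C@H](C)[C@@H]2[C@@H](OC(C)=O)C(=O)[C@@H](OC(=O)C=C)C=C)O1
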